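**Retrosynthetic overview**
- The target comes from a benzyl-protected oxolanyl acetate whose future CH2OH is carried as CH2Bpin, so the tertiary acetate can be installed with no hydroxyl protection.
- The oxolane (the only ring formed) is closed by a SmI2 ketyl–olefin 5-exo cyclisation: the ketyl carbon (future C3) bonds to the β-carbon of an alkenyl boronate (future C4). Both new stereocentres are set from the benzylic ether centre, and the alkoxide is acetylated in the same pot.
- The cyclisation precursor comes from cross-metathesis of an allyl ether ketone with vinyl-Bpin; the ketone comes from a Weinreb amide and a benzylic Grignard reagent; the ether comes from Williamson alkylation of an (S)-aryl vinyl carbinol.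
- The (S)-carbinol comes from lipase resolution of the adduct of veratraldehyde and vinylmagnesium bromide.

Assumption: the SMILES is read as (3S,4R,5S) on the oxolane (aryl/CH2OH trans, CH2OH/OAc trans, benzyl/CH2OH cis); compounds 1, 2, 5, 7 and 11 are taken as catalogue items.

**Step 1**
Reactants: 1 3,4-dimethoxybenzaldehyde; 2 vinylmagnesium bromide
Product: 3 rac-1-(3,4-dimethoxyphenyl)prop-2-en-1-ol
Conditions: THF, 0 °C; aq NH4Cl
Reagents that add atoms: vinylmagnesium bromide, C=C[Mg]Br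
Why: Grignard 1,2-addition to an aryl aldehyde; the carbinol centre is formed racemic and is resolved in step 2.

**Step 2**
Reactants: 3 rac-1-(3,4-dimethoxyphenyl)prop-2-en-1-ol
Product: 4 (S)-1-(3,4-dimethoxyphenyl)prop-2-en-1-ol
Conditions: Novozym 435 (immobilised Candida antarctica lipase B), vinyl acetate, MTBE, 30 °C, stopped at about 52% conversion; chromatography
Reagents that add atoms: none
Why: Lipase kinetic resolution by enantioselective transesterification; by the Kazlauskas rule the (R)-aryl carbinol is acylated and the (S)-alcohol is left in high ee (maximum yield 50%).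

**Step 3**
Reactants: 4 (S)-1-(3,4-dimethoxyphenyl)prop-2-en-1-ol; 5 2-chloro-N-methoxy-N-methylacetamide
Product: 6 (S)-2-{[1-(3,4-dimethoxyphenyl)prop-2-en-1-yl]oxy}-N-methoxy-N-methylacetamide
Conditions: NaH (1.05 equiv), THF, 0 °C; then 5, Bu4NI (cat.), 0 °C → rt
Reagents that add atoms: 2-chloro-N-methoxy-N-methylacetamide, CON(C)C(=O)CCl
Why: Williamson ether synthesis (SN2 at the α-chloro amide); the Weinreb amide is inert to the alkoxide and the carbinol centre is not touched, while the limited base avoids enolate [2,3]-Wittig rearrangement.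

**Step 4**
Reactants: 7 4-(benzyloxy)-3-methoxybenzyl alcohol
Product: 8 4-(benzyloxy)-3-methoxybenzyl chloride
Conditions: SOCl2 (1.2 equiv), CH2Cl2, 0 °C → rt
Reagents that add atoms: thionyl chloride, O=S(Cl)Cl
Why: Chlorodehydroxylation of an electron-rich benzylic alcohol through its chlorosulfite.

**Step 5**
Reactants: 8 4-(benzyloxy)-3-methoxybenzyl chloride; 6 (S)-2-{[1-(3,4-dimethoxyphenyl)prop-2-en-1-yl]oxy}-N-methoxy-N-methylacetamide
Product: 10 (S)-1-[4-(benzyloxy)-3-methoxyphenyl]-3-{[1-(3,4-dimethoxyphenyl)prop-2-en-1-yl]oxy}propan-2-one, via benzylic magnesium chloride 9 (not isolated)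
Conditions: 8, Mg turnings (BrCH2CH2Br-activated), THF, 0 °C, slow addition; then 6, −20 → 0 °C; aq NH4Cl
Reagents that add atoms: none
Why: Weinreb ketone synthesis; the chelated tetrahedral adduct prevents over-addition and collapses to the ketone only on work-up, so the base-sensitive α-allyloxy ketone never meets the Grignard reagent.

**Step 6**
Reactants: 10 (S)-1-[4-(benzyloxy)-3-methoxyphenyl]-3-{[1-(3,4-dimethoxyphenyl)prop-2-en-1-yl]oxy}propan-2-one; 11 vinylboronic acid pinacol ester
Product: 12 (S,E)-1-[4-(benzyloxy)-3-methoxyphenyl]-3-{[1-(3,4-dimethoxyphenyl)-3-(4,4,5,5-tetramethyl-1,3,2-dioxaborolan-2-yl)prop-2-en-1-yl]oxy}propan-2-one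
Conditions: 11 (3 equiv), second-generation Grubbs catalyst RuCl2(=CHPh)(H2IMes)(PCy3) (5 mol%), 1,4-benzoquinone (10 mol%), CH2Cl2, 40 °C
Reagents that add atoms: vinylboronic acid pinacol ester, C=CB1OC(C)(C)C(C)(C)O1
Why: Olefin cross-metathesis, which is E-selective with vinyl-Bpin and tolerates the ketone; benzoquinone suppresses Ru–H isomerisation of the allyl ether.

**Step 7**
Reactants: 12 (S,E)-1-[4-(benzyloxy)-3-methoxyphenyl]-3-{[1-(3,4-dimethoxyphenyl)-3-(4,4,5,5-tetramethyl-1,3,2-dioxaborolan-2-yl)prop-2-en-1-yl]oxy}propan-2-one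
Product: 14 (3S,4R,5S)-3-[4-(benzyloxy)-3-methoxybenzyl]-5-(3,4-dimethoxyphenyl)-4-[(4,4,5,5-tetramethyl-1,3,2-dioxaborolan-2-yl)methyl]oxolan-3-yl acetate, via trivalent samarium alkoxide 13 (not isolated)
Conditions: SmI2 (2.3 equiv), HMPA (8 equiv), t-BuOH (2 equiv), THF (0.01 M), −78 → 0 °C; then Ac2O (10 equiv), DMAP (1 equiv), 0 °C → rt
Reagents that add atoms: acetic anhydride, CC(=O)OC(C)=O
Why: Proposed new method: SmI2–HMPA reduces the ketone to a ketyl radical anion (a carbonyl carbon made nucleophilic) that adds 5-exo-trig to the electrophilic β-carbon of the alkenyl boronate, giving an α-boryl radical stabilised by the empty boron p orbital, which is reduced and protonated by t-BuOH; a chair-like Beckwith–Houk transition state with the aryl group pseudo-equatorial and the bulky O–Sm(HMPA)n group anti to the alkene puts CH2B trans to aryl (C4) and oxygen trans to CH2B with benzyl cis (C3), and the samarium alkoxide, which cannot chelate the trans boronate, is acetylated in the pot; closest known reaction type: SmI2/HMPA ketyl–olefin 5-exo cyclisation with anti selectivity and in-situ electrophile trapping, combined with Giese-type radical addition to vinyl pinacol boronates.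

**Step 8**
Reactants: 14 (3S,4R,5S)-3-[4-(benzyloxy)-3-methoxybenzyl]-5-(3,4-dimethoxyphenyl)-4-[(4,4,5,5-tetramethyl-1,3,2-dioxaborolan-2-yl)methyl]oxolan-3-yl acetate
Product: 15 (3S,4R,5S)-3-[4-(benzyloxy)-3-methoxybenzyl]-5-(3,4-dimethoxyphenyl)-4-(hydroxymethyl)oxolan-3-yl acetate
Conditions: NaBO3·4H2O (3 equiv), THF/H2O 1:1, 0 °C → rt, 1–2 h; pH 7 buffer quench
Reagents that add atoms: sodium perborate, [Na+].[O-]OB=O
Why: Oxidation of the primary C–B bond by perborate (1,2-boron-to-oxygen shift); the mild pH and short time spare the hindered tertiary acetate, and no stereocentre is involved.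

**Step 9**
Reactants: 15 (3S,4R,5S)-3-[4-(benzyloxy)-3-methoxybenzyl]-5-(3,4-dimethoxyphenyl)-4-(hydroxymethyl)oxolan-3-yl acetate
Product: 16 (3S,4R,5S)-5-(3,4-dimethoxyphenyl)-3-(4-hydroxy-3-methoxybenzyl)-4-(hydroxymethyl)oxolan-3-yl acetate
Conditions: H2 (1 atm), 10% Pd/C, EtOAc, rt, stopped at full debenzylation
Reagents that add atoms: none
Why: Catalytic hydrogenolysis of the aryl benzyl ether, which is much faster than cleavage of the cyclic benzylic C–O bond; neutral conditions avoid acetyl migration to the primary alcohol.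

**Compound list**
1 | 3,4-dimethoxybenzaldehyde | COc1ccc(C=O)cc1OC | starting material
2 | vinylmagnesium bromide | C=C[Mg]Br | starting material
3 | rac-1-(3,4-dimethoxyphenyl)prop-2-en-1-ol | C=CC(O)c1ccc(OC)c(OC)c1 | intermediate
4 | (S)-1-(3,4-dimethoxyphenyl)prop-2-en-1-ol | C=C[C@H](O)c1ccc(OC)c(OC)c1 | intermediate
5 | 2-chloro-N-methoxy-N-methylacetamide | CON(C)C(=O)CCl | starting material
6 | (S)-2-{[1-(3,4-dimethoxyphenyl)prop-2-en-1-yl]oxy}-N-methoxy-N-methylacetamide | C=C[C@H](OCC(=O)N(C)OC)c1ccc(OC)c(OC)c1 | intermediate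
7 | 4-(benzyloxy)-3-methoxybenzyl alcohol | COc1cc(CO)ccc1OCc1ccccc1 | starting material
8 | 4-(benzyloxy)-3-methoxybenzyl chloride | COc1cc(CCl)ccc1OCc1ccccc1 | intermediate
9 | [4-(benzyloxy)-3-methoxybenzyl]magnesium chloride | COc1cc(C[Mg]Cl)ccc1OCc1ccccc1 | intermediate (not isolated)
10 | (S)-1-[4-(benzyloxy)-3-methoxyphenyl]-3-{[1-(3,4-dimethoxyphenyl)prop-2-en-1-yl]oxy}propan-2-one | C=C[C@H](OCC(=O)Cc1ccc(OCc2ccccc2)c(OC)c1)c1ccc(OC)c(OC)c1 | intermediate
11 | vinylboronic acid pinacol ester | C=CB1OC(C)(C)C(C)(C)O1 | starting material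
12 | (S,E)-1-[4-(benzyloxy)-3-methoxyphenyl]-3-{[1-(3,4-dimethoxyphenyl)-3-(4,4,5,5-tetramethyl-1,3,2-dioxaborolan-2-yl)prop-2-en-1-yl]oxy}propan-2-one | CC1(C)OB(/C=C/[C@H](OCC(=O)Cc2ccc(OCc3ccccc3)c(OC)c2)c2ccc(OC)c(OC)c2)OC1(C)C | intermediate
13 | diiodosamarium (trivalent samarium) (3S,4R,5S)-3-[4-(benzyloxy)-3-methoxybenzyl]-5-(3,4-dimethoxyphenyl)-4-[(pinacolboryl)methyl]oxolan-3-olate | COc1cc(C[C@@]2(O[Sm](I)I)CO[C@H](c3ccc(OC)c(OC)c3)[C@H]2CB4OC(C)(C)C(C)(C)O4)ccc1OCc5ccccc5 | intermediate (not isolated)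
14 | (3S,4R,5S)-3-[4-(benzyloxy)-3-methoxybenzyl]-5-(3,4-dimethoxyphenyl)-4-[(4,4,5,5-tetramethyl-1,3,2-dioxaborolan-2-yl)methyl]oxolan-3-yl acetate | COc1cc(C[C@@]2(OC(C)=O)CO[C@H](c3ccc(OC)c(OC)c3)[C@H]2CB4OC(C)(C)C(C)(C)O4)ccc1OCc5ccccc5 | intermediate
15 | (3S,4R,5S)-3-[4-(benzyloxy)-3-methoxybenzyl]-5-(3,4-dimethoxyphenyl)-4-(hydroxymethyl)oxolan-3-yl acetate | COc1cc(C[C@@]2(OC(C)=O)CO[C@H](c3ccc(OC)c(OC)c3)[C@H]2CO)ccc1OCc4ccccc4 | intermediate
16 | (3S,4R,5S)-5-(3,4-dimethoxyphenyl)-3-(4-hydroxy-3-methoxybenzyl)-4-(hydroxymethyl)oxolan-3-yl acetate | COc1cc(C[C@@]2(OC(C)=O)CO[C@H](c3ccc(OC)c(OC)c3)[C@H]2CO)ccc1O | target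

**Step count**
Total steps: 9. Longest linear sequence: 8 (steps 1, 2, 3, 5, 6, 7, 8, 9 from 3,4-dimethoxybenzaldehyde); step 4 is a one-step side branch.

**Three steps most likely to fail**

Step 7 (key cyclisation). The risks are loss of the tether by expulsion of the α-alkoxide from the ketyl, an unfavourable diastereomer ratio with the boronate acceptor, and incomplete acetylation of the hindered alkoxide. The fallback sets out from 10 and comes back at 15, and does without the boron handle. Ketone 10 is added slowly to SmI2/HMPA in THF at 0 °C with no proton source, so that the ketyl closes 5-exo onto the unactivated vinyl group with the same anti sense. The primary alkylsamarium formed is then trapped with dry O2 to give (3S,4R,5S)-3-[4-(benzyloxy)-3-methoxybenzyl]-5-(3,4-dimethoxyphenyl)-4-(hydroxymethyl)oxolan-3-ol F2. The primary hydroxyl is silylated (TBSCl, imidazole, DMF, 0 °C) to give (3S,4R,5S)-3-[4-(benzyloxy)-3-methoxybenzyl]-4-{[(tert-butyldimethylsilyl)oxy]methyl}-5-(3,4-dimethoxyphenyl)oxolan-3-ol F3. The tertiary hydroxyl is acetylated (Ac2O, DMAP, Et3N, 50 °C) to give (3S,4R,5S)-3-[4-(benzyloxy)-3-methoxybenzyl]-4-{[(tert-butyldimethylsilyl)oxy]methyl}-5-(3,4-dimethoxyphenyl)oxolan-3-yl acetate F4. Desilylation under acidic fluoride (HF·pyridine, THF/pyridine, 0 °C) then gives 15.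

Step 6 (cross-metathesis). The allylic position is branched and doubly activated (aryl, ether), so the metathesis may be slow and Ru–H isomerisation to the enol ether may compete. The fallback sets out from 10 and comes back at 12. Lemieux–Johnson cleavage of the vinyl group (OsO4 cat., NaIO4, 2,6-lutidine, dioxane/H2O) gives (R)-2-{3-[4-(benzyloxy)-3-methoxyphenyl]-2-oxopropoxy}-2-(3,4-dimethoxyphenyl)acetaldehyde F1. The spatial arrangement is unchanged; the descriptor changes only because CHO outranks aryl. F1 is used crude, to avoid epimerisation, in a Takai-type chromium boron-olefination (Cl2CHBpin, CrCl2, LiI, THF, rt). This is aldehyde-selective over the ketone and E-selective, and gives 12.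

Step 8 (C–B oxidation). Mildly basic perborate may let the acetyl group migrate from the tertiary oxygen to the new primary alkoxide, or cleave it. The fallback sets out from 14 and comes back at 15. The boronate is converted with KHF2 (MeOH/H2O, rt) into potassium {[(2S,3R,4S)-4-acetoxy-4-[4-(benzyloxy)-3-methoxybenzyl]-2-(3,4-dimethoxyphenyl)oxolan-3-yl]methyl}trifluoroborate F5. F5 is oxidised within minutes by Oxone (acetone/H2O, rt) under slightly acidic conditions, where acyl migration is slow, to give 15.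

**Further compounds**
F1 | step 6 | (R)-2-{3-[4-(benzyloxy)-3-methoxyphenyl]-2-oxopropoxy}-2-(3,4-dimethoxyphenyl)acetaldehyde | O=C[C@H](OCC(=O)Cc1ccc(OCc2ccccc2)c(OC)c1)c1ccc(OC)c(OC)c1
F2 | step 7 | (3S,4R,5S)-3-[4-(benzyloxy)-3-methoxybenzyl]-5-(3,4-dimethoxyphenyl)-4-(hydroxymethyl)oxolan-3-ol | COc1cc(C[C@@]2(O)CO[C@H](c3ccc(OC)c(OC)c3)[C@H]2CO)ccc1OCc4ccccc4
F3 | step 7 | (3S,4R,5S)-3-[4-(benzyloxy)-3-methoxybenzyl]-4-{[(tert-butyldimethylsilyl)oxy]methyl}-5-(3,4-dimethoxyphenyl)oxolan-3-ol | COc1cc(C[C@@]2(O)CO[C@H](c3ccc(OC)c(OC)c3)[C@H]2CO[Si](C)(C)C(C)(C)C)ccc1OCc4ccccc4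
F4 | step 7 | (3S,4R,5S)-3-[4-(benzyloxy)-3-methoxybenzyl]-4-{[(tert-butyldimethylsilyl)oxy]methyl}-5-(3,4-dimethoxyphenyl)oxolan-3-yl acetate | COc1cc(C[C@@]2(OC(C)=O)CO[C@H](c3ccc(OC)c(OC)c3)[C@H]2CO[Si](C)(C)C(C)(C)C)ccc1OCc4ccccc4
F5 | step 8 | potassium {[(2S,3R,4S)-4-acetoxy-4-[4-(benzyloxy)-3-methoxybenzyl]-2-(3,4-dimethoxyphenyl)oxolan-3-yl]methyl}trifluoroborate | COc1cc(C[C@@]2(OC(C)=O)CO[C@H](c3ccc(OC)c(OC)c3)[C@H]2C[B-](F)(F)F)ccc1OCc4ccccc4.[K+]
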